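**Retrosynthetic overview** (locants: dienone ring C1 (C=O) to C6 with C4 quaternary; side chain C7 = CH2, C8 = CH; ring A = guaiacyl ring, ring B = dienone ring)
1. Target ⇐ desilylation ⇐ methoxylative para-dearomatisation of the ring B phenol; the C4–OMe bond and the quaternary centre are made last, on the complete skeleton.
2. C8–C4 bond ⇐ Friedel–Crafts capture of a phenonium ion by 2-allyl-5-methoxyphenol; ring A shifts from C8 to C7 (1,2-aryl shift) while ring B enters C8 with inversion.
3. The 2-arylpropyl tosylate (ring A on C8) ⇐ guaiacol + (R)-propylene oxide (Friedel–Crafts opening at the internal carbon, inversion); guaiacol ⇐ catechol.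
4. 2-Allyl-5-methoxyphenol ⇐ resorcinol (O-methylation, O-allylation, Claisen rearrangement).
5. No ring is built: ring A (from catechol) and ring B (from resorcinol) are carried as arenes, and ring B becomes the cyclohexadienone in the penultimate step.

In the new iodane-controlled step 9, the reagent enantiomer that gives the (4S)-epimer is chosen by trial.

**Step 1**
Reactants: 1 catechol (benzene-1,2-diol)
Product: 2 guaiacol (2-methoxyphenol)
Conditions: MeI (1.0 equiv), K2CO3, acetone, reflux
Reagents that add atoms: iodomethane, CI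
Why: Williamson mono-O-methylation, where one equivalent of MeI keeps the reaction largely at the mono-ether and catechol and veratrole are removed by extraction and distillation.

**Step 2**
Reactants: 2 guaiacol; 3 (R)-propylene oxide [(2R)-2-methyloxirane]
Product: 4 (2R)-2-(4-hydroxy-3-methoxyphenyl)propan-1-ol
Conditions: CF3SO3H (5 mol %), (CF3)2CHOH, −20 → 0 °C, 2 in threefold excess
Reagents that add atoms: none
Why: Friedel–Crafts alkylation by epoxide ring opening, in which the position of 2 para to OH attacks the more substituted carbon of the acid-activated epoxide in a borderline SN2 opening with inversion, so (R)-3 gives (R)-4 (the descriptor is kept only because the CIP priorities change).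

**Step 3**
Reactants: 4 (2R)-2-(4-hydroxy-3-methoxyphenyl)propan-1-ol
Product: 6 (2R)-2-{3-methoxy-4-[(triisopropylsilyl)oxy]phenyl}propan-1-ol, via sodium phenolate 5 (not isolated)
Conditions: NaH (1.0 equiv), THF, 0 °C; then iPr3SiCl, 0 °C → rt
Reagents that add atoms: chlorotri(propan-2-yl)silane, CC(C)[Si](Cl)(C(C)C)C(C)C
Why: Chemoselective O-silylation, since one equivalent of NaH deprotonates only the phenol (pKa about 10 against 16) and the phenolate is silylated; the silyl ether keeps the para oxygen a strong donor for step 8 and shields ring A in step 9.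

**Step 4**
Reactants: 6 (2R)-2-{3-methoxy-4-[(triisopropylsilyl)oxy]phenyl}propan-1-ol
Product: 7 (2R)-2-{3-methoxy-4-[(triisopropylsilyl)oxy]phenyl}propyl 4-methylbenzenesulfonate
Conditions: TsCl, Et3N, 4-(dimethylamino)pyridine (5 mol %), CH2Cl2, 0 °C
Reagents that add atoms: 4-methylbenzenesulfonyl chloride, Cc1ccc(cc1)S(Cl)(=O)=O
Why: Standard sulfonylation of a primary alcohol, which leaves the stereocentre untouched.

**Step 5**
Reactants: 8 resorcinol (benzene-1,3-diol)
Product: 9 3-methoxyphenol
Conditions: MeI (1.0 equiv), K2CO3, acetone, reflux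
Reagents that add atoms: iodomethane, CI
Why: Williamson mono-O-methylation of a symmetrical diphenol, with the diether and unreacted resorcinol separated by base extraction.

**Step 6**
Reactants: 9 3-methoxyphenol
Product: 10 1-methoxy-3-(prop-2-en-1-yloxy)benzene
Conditions: allyl bromide, K2CO3, acetone, reflux
Reagents that add atoms: allyl bromide (3-bromoprop-1-ene), C=CCBr
Why: Williamson O-allylation of the phenol.

**Step 7**
Reactants: 10 1-methoxy-3-(prop-2-en-1-yloxy)benzene
Product: 11 2-allyl-5-methoxyphenol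
Conditions: N,N-diethylaniline, 200 °C
Reagents that add atoms: none
Why: Aromatic Claisen rearrangement followed by tautomerisation, which delivers the allyl group mainly to the ortho carbon para to OMe (expected about 2:1 over 2-allyl-3-methoxyphenol, removed by chromatography).

**Step 8 (key step)**
Reactants: 7 (2R)-2-{3-methoxy-4-[(triisopropylsilyl)oxy]phenyl}propyl 4-methylbenzenesulfonate; 11 2-allyl-5-methoxyphenol
Product: 13 2-allyl-5-methoxy-4-[(2R)-1-{3-methoxy-4-[(triisopropylsilyl)oxy]phenyl}propan-2-yl]phenol, via phenonium tosylate 12 (not isolated)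
Conditions: (CF3)2CHOH, 2,6-di-tert-butylpyridine (1.2 equiv), 11 (2 equiv), 40 °C
Reagents that add atoms: none
Why: Wagner–Meerwein 1,2-aryl shift by neighbouring-group participation, ended by Friedel–Crafts alkylation: the para-silyloxyaryl ring displaces tosylate from C7 to give phenonium ion 12, and its more substituted carbon C8 is attacked anti to the bridging ring by the carbon of 11 that is para to OH and ortho to OMe, so ring A ends on C7 and C8 is formed with inversion as (R).

**Step 9**
Reactants: 13 2-allyl-5-methoxy-4-[(2R)-1-{3-methoxy-4-[(triisopropylsilyl)oxy]phenyl}propan-2-yl]phenol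
Product: 15 (4S)-2-allyl-4,5-dimethoxy-4-[(2R)-1-{3-methoxy-4-[(triisopropylsilyl)oxy]phenyl}propan-2-yl]cyclohexa-2,5-dien-1-one, via aryloxyiodane 14 (not isolated)
Conditions: C2-symmetric 2,2′-{[2-(diacetoxy-λ3-iodanyl)-1,3-phenylene]bis(oxy)}bis[N-(2,4,6-trimethylphenyl)propanamide] (1.1 equiv, antipode chosen for the 4S configuration), CH2Cl2–MeOH (1:1), −40 °C
Reagents that add atoms: methanol, CO
Why: Proposed new method: reagent-controlled methoxylative para-dearomatisation of a 4-sec-alkylphenol to a quaternary quinol ether, in which ligand exchange gives aryloxyiodane 14 and MeOH adds to C4 while the phenol is still bound to trivalent iodine (associative, SN2′-like), the folded hydrogen-bonded lactamide arms of the C2-symmetric reagent screening one ring face so that (4S) is set under reagent control (the intrinsic bias from C8, CH3 against CH2Ar, is small); the closest known reaction types are PhI(OAc)2/MeOH quinol-ether formation and enantioselective oxidative dearomatisations (spirolactonisation, quinol formation) with chiral iodoarene–lactamide reagents.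

**Step 10**
Reactants: 15 (4S)-2-allyl-4,5-dimethoxy-4-[(2R)-1-{3-methoxy-4-[(triisopropylsilyl)oxy]phenyl}propan-2-yl]cyclohexa-2,5-dien-1-one
Product: 16 (4S)-2-allyl-4-[(2R)-1-(4-hydroxy-3-methoxyphenyl)propan-2-yl]-4,5-dimethoxycyclohexa-2,5-dien-1-one (CNP0370214.1)
Conditions: Bu4NF, AcOH, THF, 0 °C
Reagents that add atoms: none
Why: Fluoride-mediated cleavage of the aryl silyl ether, buffered with AcOH so that the dienone and vinylogous ester are not exposed to base.

**Compound list**
1 | catechol (benzene-1,2-diol) | Oc1ccccc1O | starting material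
2 | guaiacol (2-methoxyphenol) | COc1ccccc1O | intermediate
3 | (R)-propylene oxide [(2R)-2-methyloxirane] | C[C@@H]1CO1 | starting material
4 | (2R)-2-(4-hydroxy-3-methoxyphenyl)propan-1-ol | C[C@@H](CO)c1ccc(O)c(OC)c1 | intermediate
5 | sodium 4-[(2R)-1-hydroxypropan-2-yl]-2-methoxyphenolate | C[C@@H](CO)c1ccc([O-])c(OC)c1.[Na+] | intermediate (not isolated)
6 | (2R)-2-{3-methoxy-4-[(triisopropylsilyl)oxy]phenyl}propan-1-ol | C[C@@H](CO)c1ccc(O[Si](C(C)C)(C(C)C)C(C)C)c(OC)c1 | intermediate
7 | (2R)-2-{3-methoxy-4-[(triisopropylsilyl)oxy]phenyl}propyl 4-methylbenzenesulfonate | C[C@@H](COS(=O)(=O)c1ccc(C)cc1)c1ccc(O[Si](C(C)C)(C(C)C)C(C)C)c(OC)c1 | intermediate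
8 | resorcinol (benzene-1,3-diol) | Oc1cccc(O)c1 | starting material
9 | 3-methoxyphenol | COc1cccc(O)c1 | intermediate
10 | 1-methoxy-3-(prop-2-en-1-yloxy)benzene | C=CCOc1cccc(OC)c1 | intermediate
11 | 2-allyl-5-methoxyphenol | C=CCc1ccc(OC)cc1O | intermediate
12 | phenonium ion pair: 5-methoxy-1-methyl-6-(triisopropylsilyloxy)spiro[2.5]octadienyl cation tosylate (methyl-bearing carbon as in 7, S by CIP; spiro carbon as a mixture) | C[C@H]1CC12C=CC(=[O+][Si](C(C)C)(C(C)C)C(C)C)C(OC)=C2.Cc1ccc(cc1)S([O-])(=O)=O | intermediate (not isolated)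
13 | 2-allyl-5-methoxy-4-[(2R)-1-{3-methoxy-4-[(triisopropylsilyl)oxy]phenyl}propan-2-yl]phenol | C=CCc1cc([C@H](C)Cc2ccc(O[Si](C(C)C)(C(C)C)C(C)C)c(OC)c2)c(OC)cc1O | intermediate
14 | acetoxy(aryloxy)-λ3-iodane: 13 bound through its phenolic oxygen to the iodine of the chiral reagent, one acetate displaced (the structure does not show the hand of the reagent) | CC(=O)OI(Oc1cc(OC)c([C@H](C)Cc2ccc(O[Si](C(C)C)(C(C)C)C(C)C)c(OC)c2)cc1CC=C)c1c(OC(C)C(=O)Nc2c(C)cc(C)cc2C)cccc1OC(C)C(=O)Nc1c(C)cc(C)cc1C | intermediate (not isolated)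
15 | (4S)-2-allyl-4,5-dimethoxy-4-[(2R)-1-{3-methoxy-4-[(triisopropylsilyl)oxy]phenyl}propan-2-yl]cyclohexa-2,5-dien-1-one | C=CCC1=C[C@@](OC)([C@H](C)Cc2ccc(O[Si](C(C)C)(C(C)C)C(C)C)c(OC)c2)C(OC)=CC1=O | intermediate
16 | (4S)-2-allyl-4-[(2R)-1-(4-hydroxy-3-methoxyphenyl)propan-2-yl]-4,5-dimethoxycyclohexa-2,5-dien-1-one | C=CCC1=C[C@@](OC)([C@H](C)Cc2ccc(O)c(OC)c2)C(OC)=CC1=O | target

**Totals**
Total steps: 10. Longest linear sequence: 7 (steps 1, 2, 3, 4, 8, 9, 10); steps 5–7 make the second fragment.

**Three steps most likely to fail**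

Step 2 (Friedel–Crafts opening of propylene oxide). Risks are attack para to OMe instead of para to OH, O-alkylation, opening at the terminal carbon and opening by the solvent. The fallback sets out from 2 and comes back at 6, replacing the epoxide opening by cross-coupling and asymmetric hydroboration. Guaiacol 2 is brominated para to the hydroxyl (Bu4NBr3, CH2Cl2/MeOH) to 4-bromo-2-methoxyphenol F1. Silylation (iPr3SiCl, imidazole, DMF) gives (4-bromo-2-methoxyphenoxy)tri(propan-2-yl)silane F2. Suzuki coupling with isopropenylboronic acid pinacol ester (PdCl2(dppf), K3PO4, dioxane/water, 80 °C) gives [2-methoxy-4-(prop-1-en-2-yl)phenoxy]tri(propan-2-yl)silane F3. Copper hydride-catalysed enantioselective anti-Markovnikov hydroboration with pinacolborane (Cu(OAc)2, DTBM-SEGPHOS enantiomer chosen for the S product) gives {2-methoxy-4-[(2S)-1-(4,4,5,5-tetramethyl-1,3,2-dioxaborolan-2-yl)propan-2-yl]phenoxy}tri(propan-2-yl)silane F4. Oxidation with NaBO3·4H2O (retention) gives 6.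

Step 8 (phenonium shift and Friedel–Crafts capture). Risks are O-alkylation of 11, acid-induced cyclisation of the o-allylphenol, attack at the primary carbon (no shift) and elimination. The fallback sets out from 7 and 9 and comes back at 13; it uses the more robust nucleophile 9 and installs the allyl group after the key step. Solvolysis of 7 in (CF3)2CHOH with 3-methoxyphenol 9 (3 equiv) and 2,6-di-tert-butylpyridine gives, by the same aryl shift, 3-methoxy-4-[(2R)-1-{3-methoxy-4-[(triisopropylsilyl)oxy]phenyl}propan-2-yl]phenol F5. O-Allylation (allyl bromide, K2CO3, acetone) gives {2-methoxy-4-[(2R)-2-(2-methoxy-4-(prop-2-en-1-yloxy)phenyl)propyl]phenoxy}tri(propan-2-yl)silane F6. Claisen rearrangement (N,N-diethylaniline, 190 °C) to the free ortho carbon gives 13.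

Step 9 (the proposed new step). Risks are weak facial control at the remote para carbon, ortho attack of MeOH, spirocyclisation by ring A and quinone methide formation. The fallback sets out from 13 and comes back at 15 with known chemistry only, replacing reagent control by separation and recycling. Oxidation of 13 with PhI(OAc)2 in MeOH at 0 °C gives 15 together with its C4 epimer, (4R)-2-allyl-4,5-dimethoxy-4-[(2R)-1-{3-methoxy-4-[(triisopropylsilyl)oxy]phenyl}propan-2-yl]cyclohexa-2,5-dien-1-one F7. The two diastereomers are separated by chromatography. F7 is returned to 13 by reductive aromatisation (Zn, AcOH) and oxidised again.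

**Further compounds**
F1 | step 2 | 4-bromo-2-methoxyphenol | COc1cc(Br)ccc1O
F2 | step 2 | (4-bromo-2-methoxyphenoxy)tri(propan-2-yl)silane | COc1cc(Br)ccc1O[Si](C(C)C)(C(C)C)C(C)C
F3 | step 2 | [2-methoxy-4-(prop-1-en-2-yl)phenoxy]tri(propan-2-yl)silane | COc1cc(C(C)=C)ccc1O[Si](C(C)C)(C(C)C)C(C)C
F4 | step 2 | {2-methoxy-4-[(2S)-1-(4,4,5,5-tetramethyl-1,3,2-dioxaborolan-2-yl)propan-2-yl]phenoxy}tri(propan-2-yl)silane | C[C@@H](CB1OC(C)(C)C(C)(C)O1)c1ccc(O[Si](C(C)C)(C(C)C)C(C)C)c(OC)c1
F5 | step 8 | 3-methoxy-4-[(2R)-1-{3-methoxy-4-[(triisopropylsilyl)oxy]phenyl}propan-2-yl]phenol | COc1cc(O)ccc1[C@H](C)Cc1ccc(O[Si](C(C)C)(C(C)C)C(C)C)c(OC)c1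
F6 | step 8 | {2-methoxy-4-[(2R)-2-(2-methoxy-4-(prop-2-en-1-yloxy)phenyl)propyl]phenoxy}tri(propan-2-yl)silane | C=CCOc1ccc([C@H](C)Cc2ccc(O[Si](C(C)C)(C(C)C)C(C)C)c(OC)c2)c(OC)c1
F7 | step 9 | (4R)-2-allyl-4,5-dimethoxy-4-[(2R)-1-{3-methoxy-4-[(triisopropylsilyl)oxy]phenyl}propan-2-yl]cyclohexa-2,5-dien-1-one | C=CCC1=C[C@](OC)([C@H](C)Cc2ccc(O[Si](C(C)C)(C(C)C)C(C)C)c(OC)c2)C(OC)=CC1=O
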